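**Retrosynthetic overview**
1. The last bond made is the aryl–prenyl C–C bond on ring A (the phenol ring). It comes from a new phosphinite-relay, rhodium-catalysed ortho C–H addition of the free terphenylol to 3-methylbuta-1,2-diene.
2. The ring A–ring B bond comes from a Suzuki–Miyaura coupling of (4-hydroxyphenyl)boronic acid with a ring-B iodide. The iodine is placed between two methoxy groups by directed ortho-lithiation of 2,3,5-trimethoxybiphenyl.
3. The third oxygen of ring B comes from CHO → OCHO → OH → OMe (Baeyer–Villiger, then methylation). The ring B–ring C bond comes from a Suzuki–Miyaura coupling of 3-bromo-4,5-dimethoxybenzaldehyde with phenylboronic acid.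
4. No ring is built, since all three benzene rings are bought. They are joined C to B, then A to B, and the prenyl group comes last.

Assumption: the SMILES holds no stereocentre, no E/Z-stereogenic alkene and no configurationally stable biaryl axis (rings A and C carry no ortho substituents). The target is therefore achiral and no enantiocontrol is needed.

**Route**

Step 1
Reactants: 1 3-bromo-4,5-dimethoxybenzaldehyde; 2 phenylboronic acid
Product: 3 5,6-dimethoxy-[1,1'-biphenyl]-3-carbaldehyde
Conditions: Pd(PPh3)4 (3 mol %), K2CO3 (2 equiv), toluene/EtOH/H2O, 85 °C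
Reagents that add atoms: none
Why: Suzuki–Miyaura coupling, in which the aryl bromide adds readily to zerovalent palladium and the aldehyde and methyl ethers are inert to aqueous carbonate.

Step 2
Reactants: 3 5,6-dimethoxy-[1,1'-biphenyl]-3-carbaldehyde
Product: 5 5,6-dimethoxy-[1,1'-biphenyl]-3-ol, via aryl formate 4 (not isolated)
Conditions: mCPBA (1.3 equiv), CH2Cl2, 0 °C to rt; then NaOH (aq), MeOH, rt; HCl work-up
Reagents that add atoms: mCPBA, O=C(OO)c1cccc(Cl)c1
Why: Baeyer–Villiger oxidation, in which the electron-rich aryl group (para-methoxy) migrates in the Criegee adduct in preference to hydride, and the formate is saponified in the same flask.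

Step 3
Reactants: 5 5,6-dimethoxy-[1,1'-biphenyl]-3-ol
Product: 6 2,3,5-trimethoxy-1,1'-biphenyl
Conditions: MeI (1.5 equiv), K2CO3 (2 equiv), acetone, reflux
Reagents that add atoms: iodomethane, CI
Why: Williamson ether synthesis (SN2 O-methylation of the phenoxide), with no other nucleophilic site in the molecule.

Step 4
Reactants: 6 2,3,5-trimethoxy-1,1'-biphenyl
Product: 8 4-iodo-2,3,5-trimethoxy-1,1'-biphenyl, via aryllithium 7 (not isolated)
Conditions: n-BuLi (1.2 equiv), TMEDA (1.2 equiv), THF, 0 °C, 1.5 h; then I2 (1.3 equiv), −78 °C to rt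
Reagents that add atoms: iodine, II
Why: Directed ortho-metalation, in which C4–H lies between two methoxy groups that chelate lithium together and acidify it most (the same site selectivity as 1,3-dimethoxybenzene and 1,2,4-trimethoxybenzene), and iodine traps the aryllithium at that carbon.

Step 5
Reactants: 8 4-iodo-2,3,5-trimethoxy-1,1'-biphenyl; 9 (4-hydroxyphenyl)boronic acid
Product: 10 2',3',6'-trimethoxy-[1,1':4',1''-terphenyl]-4-ol
Conditions: Pd(OAc)2 (3 mol %), SPhos (6 mol %), K3PO4 (3 equiv), 9 (1.5 equiv), dioxane/H2O (5:1), 90 °C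
Reagents that add atoms: none
Why: Suzuki–Miyaura coupling, in which the bulky electron-rich ligand SPhos handles di-ortho-substituted aryl halides, the boronic acid has no ortho substituent, and the free phenol is tolerated as its phenoxide.

Step 6
Reactants: 10 2',3',6'-trimethoxy-[1,1':4',1''-terphenyl]-4-ol; 11 3-methylbuta-1,2-diene
Product: 14 Sanshamycin B (2',3',6'-trimethoxy-3-(3-methylbut-2-en-1-yl)-[1,1':4',1''-terphenyl]-4-ol), via aryl diisopropylphosphinite 12 (not isolated), via ortho-prenylated aryl diisopropylphosphinite 13 (not isolated)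
Conditions: [RhCl(cod)]2 (2.5 mol %), iPr2PCl (12 mol %), Cs2CO3 (30 mol %), 11 (1.2 equiv, added over 6 h), toluene, 100 °C, sealed vessel; MeOH/aq NH4Cl work-up
Reagents that add atoms: none
Why: Proposed new method: iPr2PCl and the caesium phenoxide of 10 give phosphinite 12, whose phosphorus binds monovalent rhodium and holds it next to an ortho C–H bond of ring A, so oxidative addition gives a five-membered P,C-rhodacycle hydride of trivalent rhodium; allene 11 inserts into Rh–H with hydrogen going to its central carbon, and the resulting 1,1-dimethyl-π-allyl ligand couples with the aryl carbon by reductive elimination at its unhindered CH2 end (linear prenyl, not reverse prenyl) to give 13; phenoxide-catalysed P–O exchange of 13 with fresh 10 releases 14 and regenerates 12, so the overall equation is a pure addition of the C–H bond across the allene; the two ortho positions of ring A are equivalent and rings B and C are out of reach of the tether; the closest known reaction types are the phosphinite- or phosphite-relay ortho-arylation and ortho-ethylation of phenols under rhodium or ruthenium catalysis and the chelation-assisted C–H prenylation of arenes bearing fixed nitrogen directing groups with 1,1-dimethylallene, and the two have not been combined into a prenylation of a free phenol.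

**Compound list**
1 | 3-bromo-4,5-dimethoxybenzaldehyde | COc1cc(C=O)cc(Br)c1OC | starting material
2 | phenylboronic acid | OB(O)c1ccccc1 | starting material
3 | 5,6-dimethoxy-[1,1'-biphenyl]-3-carbaldehyde | COc1cc(C=O)cc(-c2ccccc2)c1OC | intermediate
4 | 5,6-dimethoxy-[1,1'-biphenyl]-3-yl formate | COc1cc(OC=O)cc(-c2ccccc2)c1OC | intermediate
5 | 5,6-dimethoxy-[1,1'-biphenyl]-3-ol | COc1cc(O)cc(-c2ccccc2)c1OC | intermediate
6 | 2,3,5-trimethoxy-1,1'-biphenyl | COc1cc(-c2ccccc2)c(OC)c(OC)c1 | intermediate
7 | (2,3,5-trimethoxy-[1,1'-biphenyl]-4-yl)lithium | COc1cc(-c2ccccc2)c(OC)c(OC)c1[Li] | intermediate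
8 | 4-iodo-2,3,5-trimethoxy-1,1'-biphenyl | COc1cc(-c2ccccc2)c(OC)c(OC)c1I | intermediate
9 | (4-hydroxyphenyl)boronic acid | OB(O)c1ccc(O)cc1 | starting material
10 | 2',3',6'-trimethoxy-[1,1':4',1''-terphenyl]-4-ol | COc1cc(-c2ccccc2)c(OC)c(OC)c1-c1ccc(O)cc1 | intermediate
11 | 3-methylbuta-1,2-diene | CC(C)=C=C | starting material
12 | 2',3',6'-trimethoxy-[1,1':4',1''-terphenyl]-4-yl diisopropylphosphinite | COc1cc(-c2ccccc2)c(OC)c(OC)c1-c1ccc(OP(C(C)C)C(C)C)cc1 | intermediate
13 | 2',3',6'-trimethoxy-3-(3-methylbut-2-en-1-yl)-[1,1':4',1''-terphenyl]-4-yl diisopropylphosphinite | COc1cc(-c2ccccc2)c(OC)c(OC)c1-c1ccc(OP(C(C)C)C(C)C)c(CC=C(C)C)c1 | intermediate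
14 | Sanshamycin B, 2',3',6'-trimethoxy-3-(3-methylbut-2-en-1-yl)-[1,1':4',1''-terphenyl]-4-ol (achiral) | COc1cc(-c2ccccc2)c(OC)c(OC)c1-c1ccc(O)c(CC=C(C)C)c1 | target

**Step count**
Total step count: 6.
Longest linear sequence: 6 steps (1 → 3 → 5 → 6 → 8 → 10 → 14).

**Three steps most likely to fail**

Step 6 (the proposed new step). The risks are slow cyclometalation of a phosphinite that has no ortho substituent, a second prenylation at the other ortho carbon, rhodium-induced oligomerisation of 11, and migration of the prenyl double bond. The fallback uses known chemistry, sets out from 10 and comes back to the route at 14. Compound 10 is O-alkylated with 3-chloro-3-methylbut-1-yne (CuCl2 1 mol %, DBU, MeCN, 0 °C) to 2',3',6'-trimethoxy-4-[(2-methylbut-3-yn-2-yl)oxy]-1,1':4',1''-terphenyl F1. The alkyne is semi-hydrogenated (H2, Pd/CaCO3 poisoned with Pb(OAc)2, quinoline, EtOAc) to 2',3',6'-trimethoxy-4-[(2-methylbut-3-en-2-yl)oxy]-1,1':4',1''-terphenyl F2. Heating F2 (N,N-diethylaniline, 160 °C) triggers an aromatic Claisen rearrangement that carries the CH2 terminus to the ortho carbon and gives 14 after tautomerisation. Only one allyl unit sits on the oxygen, so mono-prenylation is built in.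

Step 5. The iodide is flanked by two methoxy groups, so slow transmetalation may let hydrodeiodination of 8 and protodeboronation of 9 win. The fallback reverses the polarity (Negishi coupling), sets out from 6 and comes back at 10. Compound 6 is lithiated to 7 as in step 4, and ZnCl2 in THF converts 7 to chloro(2,3,5-trimethoxy-[1,1'-biphenyl]-4-yl)zinc F3. This is coupled in the same flask with commercial 1-(benzyloxy)-4-bromobenzene (Pd(OAc)2, SPhos, THF, 60 °C) to 4-(benzyloxy)-2',3',6'-trimethoxy-1,1':4',1''-terphenyl F4. Hydrogenolysis (H2, Pd/C, EtOAc/MeOH) then gives 10.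

Step 4. Part of the lithiation could go to C6 (between methoxy and phenyl) or onto ring C, giving iodide mixtures that are hard to separate. The fallback places the halogen by electrophilic substitution on a quinone instead of by deprotonation, sets out from 5 and comes back at 10.
- Oxidation: the 4-methoxyphenol 5 is oxidised (PhI(OAc)2, MeCN/H2O, 0 °C) to 2-methoxy-6-phenylcyclohexa-2,5-diene-1,4-dione F5.
- Bromination: Br2 in CHCl3 brominates the nucleophilic carbon next to the methoxy group (the alpha carbon of the vinylogous ester) to give 2-bromo-3-methoxy-5-phenylcyclohexa-2,5-diene-1,4-dione F6.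
- Reduction: Na2S2O4 (THF/H2O) reduces F6 to 4-bromo-3-methoxy-[1,1'-biphenyl]-2,5-diol F7.
- Methylation: MeI/K2CO3 (acetone, reflux) gives 4-bromo-2,3,5-trimethoxy-1,1'-biphenyl F8.
- Coupling: F8 is coupled with 9 under the conditions of step 5 to give 10.

**Further compounds**
F1 | step 6 | 2',3',6'-trimethoxy-4-[(2-methylbut-3-yn-2-yl)oxy]-1,1':4',1''-terphenyl | COc1cc(-c2ccccc2)c(OC)c(OC)c1-c1ccc(OC(C)(C)C#C)cc1
F2 | step 6 | 2',3',6'-trimethoxy-4-[(2-methylbut-3-en-2-yl)oxy]-1,1':4',1''-terphenyl | COc1cc(-c2ccccc2)c(OC)c(OC)c1-c1ccc(OC(C)(C)C=C)cc1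
F3 | step 5 | chloro(2,3,5-trimethoxy-[1,1'-biphenyl]-4-yl)zinc | COc1cc(-c2ccccc2)c(OC)c(OC)c1[Zn]Cl
F4 | step 5 | 4-(benzyloxy)-2',3',6'-trimethoxy-1,1':4',1''-terphenyl | COc1cc(-c2ccccc2)c(OC)c(OC)c1-c1ccc(OCc2ccccc2)cc1
F5 | step 4 | 2-methoxy-6-phenylcyclohexa-2,5-diene-1,4-dione | COC1=CC(=O)C=C(c2ccccc2)C1=O
F6 | step 4 | 2-bromo-3-methoxy-5-phenylcyclohexa-2,5-diene-1,4-dione | COC1=C(Br)C(=O)C=C(c2ccccc2)C1=O
F7 | step 4 | 4-bromo-3-methoxy-[1,1'-biphenyl]-2,5-diol | COc1c(Br)c(O)cc(-c2ccccc2)c1O
F8 | step 4 | 4-bromo-2,3,5-trimethoxy-1,1'-biphenyl | COc1cc(-c2ccccc2)c(OC)c(OC)c1Br
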